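# Proposed total synthesis of CNP0261293.8 by a silicon-tethered enone–alkyne photocycloaddition

## The problem

The target **28** is a monocyclic, elemane-type seco-acid: a cyclohexane in which five of the six ring carbons are stereogenic. Numbered C1 (quaternary, CH3 and vinyl), C2 (CH2), C3 (acyloxy), C4 (acrylic acid), C5 (OH) and C6 (3-hydroxyprop-1-en-2-yl), the ring carries the C1 vinyl group, both oxygens (C3, C5) and the C6 alkenyl group on one face (the "lower" face); the C1 methyl and the C4 side chain lie on the upper face. There is no second ring in the product to lean on, so relative configuration has to be set in a temporary polycycle. The C3 oxygen is 1,3-cis to the C1 vinyl group and can deliver carbon to C1 and C6, and once these are locked in a rigid frame the open face can control C4 and C5. The molecule is fragile in several ways: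

- the acrylic acid sits γ to the free C5 hydroxyl and lactonises under acid;
- the (Z)-γ-acetoxy-α-methyl enoate isomerises to E under nucleophilic catalysis and collapses to a butenolide if its acetate is lost;
- two carboxylic esters rule out hydrolytic or strongly basic end-game steps;
- the C3 and C5 hydroxyls, one acylated and one free, must be told apart.

The enabling feature is the cis-vicinal pair of alkenyl groups on C1 and C6. Joined through their inner carbons they are a cis-fused cyclobutene, the product of an enone–alkyne [2+2] photocycloaddition across C1=C6 of a 3-methylcyclohexenone whose carbonyl is C5. The C3 oxygen is placed to tether that alkyne through a removable silicon atom.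

## Retrosynthesis

**28 ⇐ 26 ⇐ 25 (protecting groups only).** No skeletal bond is cut. The acid is stored as a tert-butyl ester and the primary allylic alcohol as a 4-methoxybenzyl (PMB) ether, because both can be removed without hydroxide, fluoride or hydrogen. The PMB ether goes first (oxidatively). The ester is then cleaved under silylating conditions, so that O5 is capped at the moment the free acid appears and cannot lactonise.

**25 ⇐ 18 + 23 (C3–O acyl bond).** The enoate side chain is the most fragile part of the molecule and is attached last among the bond-forming steps. Building it on the ring by olefination would need base on a substrate with an acrylate and a free alcohol, and carrying it earlier would expose it to enolate and fluoride chemistry. The precursor, diol **18**, is simpler by the whole side chain. The forward reaction must acylate O3 in preference to O5 and must not isomerise the Z-alkene.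

**23 ⇐ 22 ⇐ 19 (side-chain acid).** The Z geometry is taken from a ring: opening butenolide **19** fixes the carboxyl and the CH2O group cis. The open form must be trapped as ester and acetate (**22**) before it can close again, and the ester must then be removed without touching the acetate.

**18 ⇐ 17 (retro-ethenolysis).** The two terminal methylene groups are removed and the inner alkene carbons are joined, which turns the vinyl and the 2-propenyl unit into one cis-fused cyclobutene. The neighbouring option, introducing the two alkenyl groups one at a time, would have to build a quaternary centre and its neighbour cis to each other in two separate stereoselective reactions. In **17** a single ring fusion encodes that relationship. The forward ring-opening metathesis must leave the α-substituted acrylate alone.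

**17 ⇐ 15 ⇐ 14 ⇐ 13 (acrylate methylene; C–Si and O–Si bonds).** The exocyclic methylene is cut back to an aminomethyl group and then to the plain acetate side chain of **13**. The cyclobutene C–H and the O3–H are traced back to a C–Si and an O–Si bond, i.e. to the intact siloxane tricycle. The aminomethylation is placed on the tricycle because there the side chain and both oxygens are trans-diaxial and no lactone can form. The elimination to the acrylate is placed after the fluoride step, so that no Michael acceptor meets an alkoxide.

**13 ⇐ 12 (C5–H bond).** The C5 alcohol comes from the ketone. Doing this on the tricycle rather than later lets the silicon bridge and the cyclobutene close the lower face, so hydride can only arrive from above.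

**12 ⇐ 11 (key disconnection: C1–C and C6–C bonds of the cyclobutene).** Two carbon–carbon bonds, two rings and two stereocentres are removed at once, leaving a monocyclic enone with one stereocentre pair. An intermolecular photocycloaddition would control neither regiochemistry nor the face. Cutting only the C1–C bond (a conjugate addition) would leave C6 unset. The forward reaction must place the CH2O-bearing alkyne carbon on C6 and add on the face of the C3 oxygen.

**11 ⇐ 6 + 8 (Si–O and Si–C(sp) bonds).** The tether is assembled from alcohol **6**, alkyne **8** and a dimethylsilyl linker. Silicon is chosen because it is later lost from both carbon and oxygen in one operation.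

**6 ⇐ 5 ⇐ 4 (C4–CH2 bond).** The acetate side chain is attached to the enone before the photochemistry rather than to ketone **12** after it. In the monocyclic enone the trans product is both the kinetic and the more stable one. In **12** the ring-fusion proton at C6 (α to the ketone and allylic to the cyclobutene) would compete with the C4 protons for the base. Enone **4** is simpler than **5** by one stereocentre.

**4 ⇐ 3 ⇐ 2 ⇐ 1 (C1=C6 double bond; C–CH3 bond).** The cyclohexenone is opened at its double bond to a keto β-ketophosphonate (**3**), and the methyl ketone is traced to the ester of **1** through Weinreb amide **2**. The stereocentre of **1** already has two chemically distinct arms, so the direction of ring closure, and with it the absolute configuration of **4**, is unambiguous. A resolution of a cyclic hydroxy-enone precursor was rejected: the two arms flanking its carbinol carbon differ too little for reliable enzymatic discrimination, and half the material would be lost.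

**8 ⇐ 7.** The alkyne component is the PMB ether of propargyl alcohol **7**. PMB is chosen over a silyl group because it must survive the fluoride step.

## Roads not taken

**Alternative 1:** The ring would be cut at C5–C6. In the forward sense a C5 aldehyde, released in situ, is attacked by the γ-carbon (C6) of a tethered (Z)-allyl pinacolboronate. This closes the cyclohexane and moves the alkene into the 1,1-disubstituted position to give the cyclised homoallylic alcohol **A1**.
- Merits: a closed, chair-like transition state sets C5 and C6 together from the boronate geometry, without an external reagent. O3 is already an ether and the acid a fluoride-labile ester. In that respect the road is better than the chosen plan, which has to discriminate O3 from O5 by sterics in step 16 and to cleave a tert-butyl ester at the very end.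
- Weak points: the open-chain substrate must already carry C1 (quaternary), C3 and C4 in the right relative configuration. The reacting γ-carbon is attached to that quaternary centre and is therefore neopentyl-like and slow. A trisubstituted Z-allylboronate must be made geometrically pure. The aldehyde α-centre (C4) can epimerise. The acrylate methylene still has to be installed afterwards.
- Comparison: the chosen plan sets against these points that C1 and C6 come from one purchased stereocentre through a tether, and that C4 and C5 are set on cyclic intermediates.

**Alternative 2:** The ring would be cut at C1–C6 and C2–C3. In the forward sense methacrolein **A2** adds to the (E,E)-silyl diene **A3** under a chiral cationic oxazaborolidine Lewis acid, [C24H25BNO][N(SO2CF3)2], to give the endo cyclohexene carbaldehyde **A4**.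
- Merits: the quaternary centre and its neighbour are set in one catalytic, intermolecular step from simple pieces, and no photochemistry is needed. In brevity up to the first cyclic intermediate and in the catalytic source of chirality this road is better than the chosen one, which buys its stereocentre and needs eight steps to reach **12**.
- Weak points: **A4** still lacks the C4 and C5 substituents, and its C4=C5 alkene has to be turned into a trans C–C/C–O pair, for which there is no direct reaction. The dioxolane on C6 needs several steps (diol release, selective oxidation, methylenation next to an epimerisable centre) to become the hydroxy-isopropenyl unit. The C–Si bond has to be oxidised in the presence of alkenes. The chiral diene and the chiral catalyst may be mismatched.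
- Comparison: the chosen plan sets against this that **12** carries every ring carbon in a directly usable form: a ketone at C5 for the C4/C5 chemistry and a cyclobutene that becomes both alkenyl groups in one ethenolysis.

**Alternative 3:** The ring would be cut at C4–C5. In the forward sense CrCl2 (divalent chromium) converts a (Z)-2-(bromomethyl)enoate into an allylchromium species that adds through C4 to a C5 aldehyde, closing the ring and creating the exocyclic acrylate in the same event, to give the cyclised hydroxy acrylate **A5**.
- Merits: the acrylate, C4 and C5 appear in one step. That replaces four steps of the chosen route (alkylation, reduction, aminomethylation, elimination), and O3 is differentiated from the start. In step economy around the acrylate this road is clearly better.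
- Weak points: the acyclic aldehyde must contain the vicinal C1 (quaternary) and C6 stereocentres and C3, so the hardest stereochemical problem is moved into open-chain chemistry. 1,2-Induction from the C3 ether to C4 in the allylmetal is uncertain. The usual fate of such hydroxy acrylates is lactonisation, here a dead end. Chromium is used in stoichiometric amount.
- Comparison: the chosen plan sets against this that all five stereocentres derive from one stereocentre through rigid cyclic intermediates, at the price of a longer sequence after the key step.

Key step: step 8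

## Route

Assumption: ketophosphonate **1**, a statin side-chain intermediate, is taken as purchasable in the (3R) form; every later stereocentre derives from its carbinol carbon.

Convention: ring carbons are numbered C1–C6 as above; the "lower face" is the face of the C3 oxygen, the "upper face" that of the C1 methyl group.

Step 1
Reactants: 1 methyl (3R)-3-[(tert-butyldimethylsilyl)oxy]-6-(dimethoxyphosphoryl)-5-oxohexanoate
Product: 2 dimethyl {(4R)-4-[(tert-butyldimethylsilyl)oxy]-6-[methoxy(methyl)amino]-2,6-dioxohexyl}phosphonate
Conditions: MeNH(OMe)·HCl, i-PrMgCl, THF, −20 → 0 °C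
Reagents that add atoms: N,O-dimethylhydroxylamine hydrochloride, CNOC.Cl
Why: Weinreb amidation of the methyl ester by the chloromagnesium amide; the β-ketophosphonate is deprotonated first and is thereby masked as its magnesium enolate, so the ester is the only electrophile and the stereocentre is untouched.

Step 2
Reactants: 2 dimethyl {(4R)-4-[(tert-butyldimethylsilyl)oxy]-6-[methoxy(methyl)amino]-2,6-dioxohexyl}phosphonate
Product: 3 dimethyl {(4S)-4-[(tert-butyldimethylsilyl)oxy]-2,6-dioxoheptyl}phosphonate
Conditions: MeMgBr (3 equiv), THF, −78 → 0 °C; aq. NH4Cl
Reagents that add atoms: methylmagnesium bromide, C[Mg]Br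
Why: Grignard addition to a Weinreb amide stops at the chelated tetrahedral intermediate and releases the methyl ketone on work-up; the first equivalent of MeMgBr re-forms the unreactive ketophosphonate enolate (the descriptor changes only because the priorities of the two arms swap).

Step 3
Reactants: 3 dimethyl {(4S)-4-[(tert-butyldimethylsilyl)oxy]-2,6-dioxoheptyl}phosphonate
Product: 4 (5S)-5-[(tert-butyldimethylsilyl)oxy]-3-methylcyclohex-2-en-1-one
Conditions: K2CO3, 18-crown-6, toluene, 25 → 50 °C
Reagents that add atoms: none
Why: Intramolecular Horner–Wadsworth–Emmons reaction: the phosphonate carbanion, the most acidic site, attacks the methyl ketone in a six-membered closure; only this direction of closure is possible, so the enone carbonyl ends up on the former phosphonate arm and the carbinol carbon becomes (5S).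

Step 4
Reactants: 4 (5S)-5-[(tert-butyldimethylsilyl)oxy]-3-methylcyclohex-2-en-1-one
Product: 5 tert-butyl 2-[(1R,6S)-6-[(tert-butyldimethylsilyl)oxy]-4-methyl-2-oxocyclohex-3-en-1-yl]acetate
Conditions: LiN(i-Pr)2, THF, −78 °C; BrCH2CO2t-Bu, DMPU, −78 → −30 °C
Reagents that add atoms: tert-butyl bromoacetate, CC(C)(C)OC(=O)CBr
Why: Kinetic α′-deprotonation gives the cross-conjugated lithium enolate, which is alkylated anti to the pseudo-axial silyloxy group; this sets C4 trans to the C3 oxygen, and the trans isomer is also the more stable one. Enolates of β-silyloxy cyclohexenones are known to survive at low temperature without losing silanolate.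

Step 5
Reactants: 5 tert-butyl 2-[(1R,6S)-6-[(tert-butyldimethylsilyl)oxy]-4-methyl-2-oxocyclohex-3-en-1-yl]acetate
Product: 6 tert-butyl 2-[(1R,6S)-6-hydroxy-4-methyl-2-oxocyclohex-3-en-1-yl]acetate
Conditions: 48% aq. HF, MeCN, 0 °C
Reagents that add atoms: none
Why: Acidic fluoride desilylation; the non-basic medium avoids β-elimination (and aromatisation) of the β-hydroxy enone and leaves the tert-butyl ester intact.

Step 6
Reactants: 7 prop-2-yn-1-ol
Product: 8 1-methoxy-4-[(prop-2-yn-1-yloxy)methyl]benzene
Conditions: NaH, 4-MeOC6H4CH2Cl, Bu4NI (cat.), THF/DMF, 0 °C → rt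
Reagents that add atoms: 4-methoxybenzyl chloride, COc1ccc(CCl)cc1
Why: Williamson ether synthesis; the PMB ether is chosen because it survives light, enolates, fluoride and ruthenium and is removed oxidatively at the end.

Step 7
Reactants: 8 1-methoxy-4-[(prop-2-yn-1-yloxy)methyl]benzene; 6 tert-butyl 2-[(1R,6S)-6-hydroxy-4-methyl-2-oxocyclohex-3-en-1-yl]acetate
Product: 11 tert-butyl 2-[(1R,6S)-6-({[3-(4-methoxybenzyloxy)prop-1-yn-1-yl]dimethylsilyl}oxy)-4-methyl-2-oxocyclohex-3-en-1-yl]acetate, via lithium acetylide 9 (not isolated), via alkynylchlorosilane 10 (not isolated)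
Conditions: 8, n-BuLi, THF, −78 °C; Me2SiCl2 (5 equiv), −78 °C → rt; evaporate; then 6, imidazole, CH2Cl2, 0 °C → rt
Reagents that add atoms: dichlorodimethylsilane, C[Si](C)(Cl)Cl
Why: Silylation of the acetylide with excess dichlorosilane gives the mono-alkynyl chlorosilane, which silylates the secondary alcohol under imidazole catalysis (standard formation of a temporary silicon tether); the labile silyl ether is purified on base-washed silica and used at once.

Step 8
Reactants: 11 tert-butyl 2-[(1R,6S)-6-({[3-(4-methoxybenzyloxy)prop-1-yn-1-yl]dimethylsilyl}oxy)-4-methyl-2-oxocyclohex-3-en-1-yl]acetate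
Product: 12 tricyclic cyclobutene ketone (cyclobutene cis-fused at C1–C6; SiMe2–O bridge to C3; C5 ketone)
Conditions: hν (350 nm, Pyrex), degassed CH2Cl2 (0.005 M), 0 °C, stopped at full conversion
Reagents that add atoms: none
Why: Excitation (n→π*) and intersystem crossing give the enone triplet, which bonds from C1 (the β-carbon) to the silicon-bound alkyne carbon; this closes the six-membered 1-oxa-2-silacyclohexane in a 6-exo-dig sense and leaves a 1,4-biradical (α-keto radical at C6, vinyl radical on the distal alkyne carbon). After spin inversion the radicals combine to form the C6–C bond and close the four-membered ring as a cyclobutene. The closest known reactions are intramolecular enone–alkyne [2+2] photocycloadditions to bicyclo[4.2.0]oct-7-en-2-ones and silicon-tethered enone–alkene photocycloadditions. C1 is controlled by the C3 stereocentre: the two-atom O–Si link can reach C1 only from the face of the C3 oxygen, with that oxygen pseudo-axial, so the methyl group is left on the upper face. C6 is controlled by C1, because a four-membered ring can only be cis-fused to the six-membered ring and the second bond therefore forms on the same lower face. The step needs the CH2O-bearing carbon on C6 and lower-face addition; the tether secures both, since bonding of the silicon-bound carbon to C6 would require a seven-membered ring and upper-face attack is geometrically out of reach. The C4 side chain, trans to the C3 oxygen, lies on the upper face and is a spectator. Long-wavelength light and stopping at full conversion limit a secondary 1,3-acyl shift of the β,γ-unsaturated ketone product.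

Step 9
Reactants: 12 tricyclic cyclobutene ketone
Product: 13 tricyclic alcohol (C5 hydroxyl on the lower face)
Conditions: NaBH4, THF/EtOH, −20 °C
Reagents that add atoms: none
Why: Hydride adds to the C5 carbonyl from the convex upper face, because the lower face is closed by the cyclobutene and the silicon bridge; this places the new hydroxyl on the lower face as in the target. The cold, weakly basic conditions leave the tert-butyl ester and the epimerisable C4 centre alone.

Step 10
Reactants: 13 tricyclic alcohol
Product: 14 tricyclic Mannich base (C4 side chain CH(CH2NMe2)CO2t-Bu)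
Conditions: LiN(i-Pr)2 (2.3 equiv), THF, −78 °C; CH2=NMe2+ I−, −78 → 0 °C
Reagents that add atoms: N,N-dimethylmethyleneiminium iodide (Eschenmoser's salt), C=[N+](C)C.[I-]
Why: Mannich reaction of the ester enolate (first half of the standard α-methylenation), with one equivalent of base consumed by the hydroxyl; in the tricycle the side chain and both oxygens are trans-diaxial, so no lactone can form. The new side-chain centre is a mixture and is removed in step 12; silicon may exchange between O3 and O5 under base, which is harmless because step 11 removes it from both.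

Step 11
Reactants: 14 tricyclic Mannich base
Product: 15 cyclobutene diol amino ester
Conditions: Bu4NF·3H2O, THF, 25 → 45 °C
Reagents that add atoms: none
Why: Fluoride attacks the alkoxy(dimethyl)silyl group, opens the Si–O bond and, through the pentacoordinate fluorosilicate, cleaves the C(sp2)–Si bond with protonation by the hydrate water (protodesilylation of a cyclic alkenylsiloxane); the high s-character of the cyclobutenyl carbon assists. PMB ether, tert-butyl ester and amine are inert to fluoride.

Step 12
Reactants: 15 cyclobutene diol amino ester
Product: 17 cyclobutene diol acrylate, via ammonium iodide 16 (not isolated)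
Conditions: MeI, CH2Cl2/MeOH, rt; then aq. NaHCO3, CH2Cl2, rt
Reagents that add atoms: none
Why: N-Methylation followed by E1cB (Hofmann-type) loss of trimethylamine completes the α-methylenation under conditions mild enough for the free diol; forming the acrylate only after the fluoride step keeps a Michael acceptor away from alkoxides.

Step 13
Reactants: 17 cyclobutene diol acrylate
Product: 18 tert-butyl 2-[(1R,2R,3S,4S,6S)-4-ethenyl-2,6-dihydroxy-3-{3-[(4-methoxybenzyl)oxy]prop-1-en-2-yl}-4-methylcyclohexyl]prop-2-enoate
Conditions: [1,3-bis(2,4,6-trimethylphenyl)imidazolidin-2-ylidene]dichloro(2-isopropoxybenzylidene)ruthenium (Hoveyda–Grubbs second-generation catalyst, 5 mol %), ethylene (1 atm), toluene, 50 °C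
Reagents that add atoms: ethylene, C=C
Why: Ring-opening metathesis with ethylene (ethenolysis), driven by cyclobutene strain: the ruthenium methylidene adds with the metal on the less substituted ring carbon, which releases the 1,1-disubstituted alkene on C6 and an alkylidene on the C1 side that ethylene turns into the vinyl group. The cis relationship of the two alkenyl groups is inherited from the ring fusion, and the α-substituted acrylate is too electron-poor and hindered to take part.

Step 14
Reactants: 19 3-methylfuran-2(5H)-one
Product: 22 4-methoxybenzyl (2Z)-4-(acetyloxy)-2-methylbut-2-enoate, via potassium hydroxy carboxylate 20 (not isolated), via hydroxy ester 21 (not isolated)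
Conditions: KOH (1.0 equiv), H2O/THF, 0 °C → rt; evaporate; 4-MeOC6H4CH2Cl, DMF, rt; then Ac2O, pyridine, 4-(dimethylamino)pyridine (cat.), 0 °C
Reagents that add atoms: potassium hydroxide, [K+].[OH-]; 4-methoxybenzyl chloride, COc1ccc(CCl)cc1; acetic anhydride, CC(=O)OC(C)=O
Why: Hydroxide opens the butenolide to the hydroxy carboxylate, whose Z geometry is fixed by the ring it comes from; O-alkylation of the carboxylate and immediate acetylation trap the open form before it can relactonise.

Step 15
Reactants: 22 4-methoxybenzyl (2Z)-4-(acetyloxy)-2-methylbut-2-enoate
Product: 23 (2Z)-4-(acetyloxy)-2-methylbut-2-enoic acid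
Conditions: CF3CO2H, anisole, CH2Cl2, 0 °C
Reagents that add atoms: none
Why: Acidolysis of the 4-methoxybenzyl ester, with the benzylic cation captured by anisole; the acetate and the Z-alkene are stable to brief cold acid, and no hydroxide is needed.

Step 16
Reactants: 18 tert-butyl 2-[(1R,2R,3S,4S,6S)-4-ethenyl-2,6-dihydroxy-3-{3-[(4-methoxybenzyl)oxy]prop-1-en-2-yl}-4-methylcyclohexyl]prop-2-enoate; 23 (2Z)-4-(acetyloxy)-2-methylbut-2-enoic acid
Product: 25 C3 ester (tert-butyl acrylate; free C5 hydroxyl; PMB ether), via mixed anhydride 24 (not isolated)
Conditions: 23, 2,4,6-Cl3C6H2COCl, Et3N, toluene, rt; then 18, toluene, 75 °C (no nucleophilic catalyst)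
Reagents that add atoms: none
Why: Yamaguchi esterification through the mixed anhydride, run thermally without a nucleophilic catalyst so that no addition–elimination pathway can isomerise the Z-alkene. The C3 hydroxyl, flanked by the C2 methylene, should react in preference to the C5 hydroxyl, which is shielded by the axial C6 substituent.

Step 17
Reactants: 25 C3 ester (tert-butyl acrylate; free C5 hydroxyl; PMB ether)
Product: 26 tert-butyl 2-[(1S,2R,3S,4S,6S)-6-{[(2Z)-4-(acetyloxy)-2-methylbut-2-enoyl]oxy}-4-ethenyl-2-hydroxy-3-(3-hydroxyprop-1-en-2-yl)-4-methylcyclohexyl]prop-2-enoate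
Conditions: DDQ, CH2Cl2/pH 7 buffer, 0 °C
Reagents that add atoms: none
Why: Oxidative PMB ether cleavage (benzylic hydride abstraction, then hydrolysis of the oxocarbenium ion); esters, the acetate and the electron-poor or unactivated alkenes do not react with the quinone.

Step 18
Reactants: 26 tert-butyl 2-[(1S,2R,3S,4S,6S)-6-{[(2Z)-4-(acetyloxy)-2-methylbut-2-enoyl]oxy}-4-ethenyl-2-hydroxy-3-(3-hydroxyprop-1-en-2-yl)-4-methylcyclohexyl]prop-2-enoate
Product: 28 2-[(1S,2R,3S,4S,6S)-6-{[(2Z)-4-(acetyloxy)-2-methylbut-2-enoyl]oxy}-4-ethenyl-2-hydroxy-3-(3-hydroxyprop-1-en-2-yl)-4-methylcyclohexyl]prop-2-enoic acid (CNP0261293.8), via tris(trimethylsilyl) derivative 27 (not isolated)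
Conditions: Me3SiOSO2CF3, 2,6-lutidine, CH2Cl2, 0 °C; then 10% aq. citric acid, THF, 0 °C
Reagents that add atoms: none
Why: Silyl triflate-mediated cleavage of the tert-butyl ester (O-silylation of the carbonyl, loss of the tert-butyl cation as isobutene) under buffered conditions; the two hydroxyls are silylated at the same time, so O5 is capped when the acid is unveiled. Brief, cold, weakly acidic hydrolysis then removes the three trimethylsilyl groups without hydroxide and without the strong acid that would close the lactone.

## Compound list

1 | methyl (3R)-3-[(tert-butyldimethylsilyl)oxy]-6-(dimethoxyphosphoryl)-5-oxohexanoate | COC(=O)C[C@H](O[Si](C)(C)C(C)(C)C)CC(=O)CP(=O)(OC)OC | starting material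
2 | dimethyl {(4R)-4-[(tert-butyldimethylsilyl)oxy]-6-[methoxy(methyl)amino]-2,6-dioxohexyl}phosphonate | CON(C)C(=O)C[C@H](O[Si](C)(C)C(C)(C)C)CC(=O)CP(=O)(OC)OC | intermediate
3 | dimethyl {(4S)-4-[(tert-butyldimethylsilyl)oxy]-2,6-dioxoheptyl}phosphonate | CC(=O)C[C@H](O[Si](C)(C)C(C)(C)C)CC(=O)CP(=O)(OC)OC | intermediate
4 | (5S)-5-[(tert-butyldimethylsilyl)oxy]-3-methylcyclohex-2-en-1-one | CC1=CC(=O)C[C@@H](O[Si](C)(C)C(C)(C)C)C1 | intermediate
5 | tert-butyl 2-[(1R,6S)-6-[(tert-butyldimethylsilyl)oxy]-4-methyl-2-oxocyclohex-3-en-1-yl]acetate | CC1=CC(=O)[C@H](CC(=O)OC(C)(C)C)[C@@H](O[Si](C)(C)C(C)(C)C)C1 | intermediate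
6 | tert-butyl 2-[(1R,6S)-6-hydroxy-4-methyl-2-oxocyclohex-3-en-1-yl]acetate | CC1=CC(=O)[C@H](CC(=O)OC(C)(C)C)[C@@H](O)C1 | intermediate
7 | prop-2-yn-1-ol | C#CCO | starting material
8 | 1-methoxy-4-[(prop-2-yn-1-yloxy)methyl]benzene | C#CCOCc1ccc(OC)cc1 | intermediate
9 | {3-[(4-methoxybenzyl)oxy]prop-1-yn-1-yl}lithium | [Li]C#CCOCc1ccc(OC)cc1 | intermediate
10 | chloro{3-[(4-methoxybenzyl)oxy]prop-1-yn-1-yl}dimethylsilane | C[Si](C)(Cl)C#CCOCc1ccc(OC)cc1 | intermediate
11 | tert-butyl 2-[(1R,6S)-6-({[3-(4-methoxybenzyloxy)prop-1-yn-1-yl]dimethylsilyl}oxy)-4-methyl-2-oxocyclohex-3-en-1-yl]acetate (photocycloaddition precursor) | CC1=CC(=O)[C@H](CC(=O)OC(C)(C)C)[C@@H](O[Si](C)(C)C#CCOCc2ccc(OC)cc2)C1 | intermediate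
12 | tricyclic cyclobutene ketone: cyclohexanone C1–C6 with C5 as carbonyl; cyclobutene cis-fused at C1–C6 on the lower face, its carbon on C1 bearing silicon and its carbon on C6 bearing CH2OPMB; SiMe2–O bridge from that carbon to C3 (lower face); C1 methyl and C4 CH2CO2t-Bu on the upper face | C2(COCc4ccc(OC)cc4)=C([Si](C)(C)O3)[C@]1(C)C[C@H]3[C@@H](CC(=O)OC(C)(C)C)C(=O)[C@@H]12 | intermediate
13 | tricyclic alcohol: as 12 with C5 reduced, hydroxyl on the lower face | C2(COCc4ccc(OC)cc4)=C([Si](C)(C)O3)[C@]1(C)C[C@H]3[C@@H](CC(=O)OC(C)(C)C)[C@H](O)[C@@H]12 | intermediate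
14 | tricyclic Mannich base: as 13 with the C4 side chain CH(CH2NMe2)CO2t-Bu (both epimers at the side-chain carbon) | C2(COCc4ccc(OC)cc4)=C([Si](C)(C)O3)[C@]1(C)C[C@H]3[C@@H](C(CN(C)C)C(=O)OC(C)(C)C)[C@H](O)[C@@H]12 | intermediate
15 | cyclobutene diol amino ester: cis-fused bicyclo[4.2.0]octene with C3 and C5 hydroxyls on the lower face, cyclobutene CH on C1 and C(CH2OPMB) on C6, C4 side chain CH(CH2NMe2)CO2t-Bu | C1(COCc3ccc(OC)cc3)=C[C@]2(C)C[C@H](O)[C@@H](C(CN(C)C)C(=O)OC(C)(C)C)[C@H](O)[C@@H]21 | intermediate
16 | trimethylammonium iodide of 15 | C1(COCc3ccc(OC)cc3)=C[C@]2(C)C[C@H](O)[C@@H](C(C[N+](C)(C)C)C(=O)OC(C)(C)C)[C@H](O)[C@@H]21.[I-] | intermediate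
17 | cyclobutene diol acrylate: as 15 with the C4 side chain C(=CH2)CO2t-Bu | C1(COCc3ccc(OC)cc3)=C[C@]2(C)C[C@H](O)[C@@H](C(=C)C(=O)OC(C)(C)C)[C@H](O)[C@@H]21 | intermediate
18 | tert-butyl 2-[(1R,2R,3S,4S,6S)-4-ethenyl-2,6-dihydroxy-3-{3-[(4-methoxybenzyl)oxy]prop-1-en-2-yl}-4-methylcyclohexyl]prop-2-enoate | C=C[C@]1(C)C[C@H](O)[C@@H](C(=C)C(=O)OC(C)(C)C)[C@H](O)[C@@H]1C(=C)COCc2ccc(OC)cc2 | intermediate
19 | 3-methylfuran-2(5H)-one | CC1=CCOC1=O | starting material
20 | potassium (2Z)-4-hydroxy-2-methylbut-2-enoate | [K+].[O-]C(=O)/C(C)=C\CO | intermediate
21 | 4-methoxybenzyl (2Z)-4-hydroxy-2-methylbut-2-enoate | COc1ccc(COC(=O)/C(C)=C\CO)cc1 | intermediate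
22 | 4-methoxybenzyl (2Z)-4-(acetyloxy)-2-methylbut-2-enoate | COc1ccc(COC(=O)/C(C)=C\COC(C)=O)cc1 | intermediate
23 | (2Z)-4-(acetyloxy)-2-methylbut-2-enoic acid | OC(=O)/C(C)=C\COC(C)=O | intermediate
24 | (2Z)-4-(acetyloxy)-2-methylbut-2-enoic 2,4,6-trichlorobenzoic anhydride | O=C(OC(=O)c1c(Cl)cc(Cl)cc1Cl)/C(C)=C\COC(C)=O | intermediate
25 | tert-butyl 2-[(1S,2R,3S,4S,6S)-6-{[(2Z)-4-(acetyloxy)-2-methylbut-2-enoyl]oxy}-4-ethenyl-2-hydroxy-3-{3-[(4-methoxybenzyl)oxy]prop-1-en-2-yl}-4-methylcyclohexyl]prop-2-enoate | C=C[C@]1(C)C[C@H](OC(=O)/C(C)=C\COC(C)=O)[C@@H](C(=C)C(=O)OC(C)(C)C)[C@H](O)[C@@H]1C(=C)COCc2ccc(OC)cc2 | intermediate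
26 | tert-butyl 2-[(1S,2R,3S,4S,6S)-6-{[(2Z)-4-(acetyloxy)-2-methylbut-2-enoyl]oxy}-4-ethenyl-2-hydroxy-3-(3-hydroxyprop-1-en-2-yl)-4-methylcyclohexyl]prop-2-enoate | C=C[C@]1(C)C[C@H](OC(=O)/C(C)=C\COC(C)=O)[C@@H](C(=C)C(=O)OC(C)(C)C)[C@H](O)[C@@H]1C(=C)CO | intermediate
27 | tris(trimethylsilyl) derivative of the target: trimethylsilyl ester, C5–O and primary O trimethylsilyl ethers | C=C[C@]1(C)C[C@H](OC(=O)/C(C)=C\COC(C)=O)[C@@H](C(=C)C(=O)O[Si](C)(C)C)[C@H](O[Si](C)(C)C)[C@@H]1C(=C)CO[Si](C)(C)C | intermediate
28 | 2-[(1S,2R,3S,4S,6S)-6-{[(2Z)-4-(acetyloxy)-2-methylbut-2-enoyl]oxy}-4-ethenyl-2-hydroxy-3-(3-hydroxyprop-1-en-2-yl)-4-methylcyclohexyl]prop-2-enoic acid | C=C[C@]1(C)C[C@H](OC(=O)/C(C)=C\COC(C)=O)[C@@H](C(=C)C(=O)O)[C@H](O)[C@@H]1C(=C)CO | target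

## Step count and risk assessment

Total step count: 18. Longest linear sequence: 15 steps (steps 1–5, 7–13 and 16–18); step 6 and steps 14–15 are side branches.

**Step 8 (key step).** What may go wrong: unproductive decay of the excited enone, because the reactive conformer must hold both the C3 tether and the C4 side chain axial; further photoreaction of the β,γ-unsaturated ketone product (1,3-acyl shift) on over-irradiation; hydrolysis of the labile alkynylsilyl ether before it is excited. Fallback: run the cycloaddition before the C4 alkylation, on a conformationally freer substrate. It sets out from **4**. Aqueous HF in MeCN gives (5S)-5-hydroxy-3-methylcyclohex-2-en-1-one F1. Silylation with chlorosilane **10** and imidazole gives the tethered enone F2. Irradiation at 350 nm gives the tricyclic ketone without the C4 side chain F3. Kinetic enolisation with LiN(i-Pr)2 and alkylation with tert-butyl bromoacetate from the open upper face then comes back to the route at **12**. The price is possible competition from the ring-fusion proton at C6 in that deprotonation, which is why this order is not the first choice.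

**Step 11 (protodesilylation).** What may go wrong: cleavage of the C(sp2)–Si bond stalling once the Si–O bond has opened, or a liberated alkoxide closing a lactone onto the tert-butyl ester during long exposure to basic fluoride. Fallback: replace fluoride-induced protodesilylation by electrophilic ipso-substitution. It sets out from **13**. N-Iodosuccinimide in MeCN exchanges silicon for iodine (iododesilylation; O3 is freed on aqueous work-up) to give the cyclobutenyl iodide diol F4. Formate reduction catalysed by Pd(OAc)2/PPh3 (HCO2H, Et3N) removes the iodine and gives the cyclobutene diol ester F5. Aminomethylation of its trianion (LiN(i-Pr)2, CH2=NMe2+ I−) comes back to the route at **15**.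

**Step 13 (ethenolysis).** What may go wrong: slow initiation on the trisubstituted cyclobutene, ring-opening oligomerisation before ethylene captures the hindered alkylidene next to the quaternary carbon, or alkene isomerisation by ruthenium hydrides. Fallback: oxidative cleavage and double methylenation in place of metathesis. It sets out from **17**. O3 (CH2Cl2, −78 °C; then PPh3) should cleave the strained, electron-rich cyclobutene in preference to the acrylate and give the keto aldehyde F6. Non-basic Takai–Lombardo methylenation of both carbonyls (Zn, CH2Br2, TiCl4), which does not epimerise C6, comes back to the route at **18**.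

**Step 16 (acylation).** What may go wrong: competing or double acylation at the C5 hydroxyl, or Z to E isomerisation of the activated acid. Fallback: make O5 unavailable by a proximity-controlled cyclic protecting group instead of relying on rate differences. It sets out from **18**.
- DDQ gives the triol F7.
- t-Bu2Si(OSO2CF3)2 with 2,6-lutidine silylates the primary alcohol first and can then close only onto the neighbouring O5. A bridge from O3 to O5 would force three lower-face substituents axial. The product is the seven-membered silylene F8, with O3 as the only free hydroxyl.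
- Esterification with mixed anhydride **24** gives the silylene ester F9.
- Me3SiOSO2CF3 with 2,6-lutidine converts the tert-butyl ester into the silylene acid F10.
- HF·pyridine removes the silylene and comes back to the route at the target **28**.

## Further compounds

F1 | step 8 | (5S)-5-hydroxy-3-methylcyclohex-2-en-1-one | CC1=CC(=O)C[C@@H](O)C1
F2 | step 8 | (5S)-5-({[3-(4-methoxybenzyloxy)prop-1-yn-1-yl]dimethylsilyl}oxy)-3-methylcyclohex-2-en-1-one | CC1=CC(=O)C[C@@H](O[Si](C)(C)C#CCOCc2ccc(OC)cc2)C1
F3 | step 8 | tricyclic cyclobutene ketone lacking the C4 side chain (as 12 with CH2 at C4) | C2(COCc4ccc(OC)cc4)=C([Si](C)(C)O3)[C@]1(C)C[C@H]3CC(=O)[C@@H]12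
F4 | step 11 | cyclobutenyl iodide diol (as 15 with iodine on the cyclobutene carbon attached to C1 and the C4 side chain CH2CO2t-Bu) | C1(COCc3ccc(OC)cc3)=C(I)[C@]2(C)C[C@H](O)[C@@H](CC(=O)OC(C)(C)C)[C@H](O)[C@@H]21
F5 | step 11 | cyclobutene diol ester (as 15 with the C4 side chain CH2CO2t-Bu) | C1(COCc3ccc(OC)cc3)=C[C@]2(C)C[C@H](O)[C@@H](CC(=O)OC(C)(C)C)[C@H](O)[C@@H]21
F6 | step 13 | keto aldehyde (as 18 with CHO in place of the vinyl group on C1 and C(=O)CH2OPMB in place of the alkenyl group on C6) | O=C[C@]1(C)C[C@H](O)[C@@H](C(=C)C(=O)OC(C)(C)C)[C@H](O)[C@@H]1C(=O)COCc2ccc(OC)cc2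
F7 | step 16 | tert-butyl 2-[(1R,2R,3S,4S,6S)-4-ethenyl-2,6-dihydroxy-3-(3-hydroxyprop-1-en-2-yl)-4-methylcyclohexyl]prop-2-enoate | C=C[C@]1(C)C[C@H](O)[C@@H](C(=C)C(=O)OC(C)(C)C)[C@H](O)[C@@H]1C(=C)CO
F8 | step 16 | di-tert-butylsilylene derivative of F7 bridging the C5 oxygen and the primary oxygen (C3 hydroxyl free) | C=C[C@]1(C)C[C@H](O)[C@@H](C(=C)C(=O)OC(C)(C)C)[C@H](O2)[C@@H]1C(=C)CO[Si]2(C(C)(C)C)C(C)(C)C
F9 | step 16 | C3 (2Z)-4-(acetyloxy)-2-methylbut-2-enoate of F8 | C=C[C@]1(C)C[C@H](OC(=O)/C(C)=C\COC(C)=O)[C@@H](C(=C)C(=O)OC(C)(C)C)[C@H](O2)[C@@H]1C(=C)CO[Si]2(C(C)(C)C)C(C)(C)C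
F10 | step 16 | silylene-protected acrylic acid (F9 without the tert-butyl group) | C=C[C@]1(C)C[C@H](OC(=O)/C(C)=C\COC(C)=O)[C@@H](C(=C)C(=O)O)[C@H](O2)[C@@H]1C(=C)CO[Si]2(C(C)(C)C)C(C)(C)C
A1 | alternative 1 | cyclised homoallylic alcohol: 2-(trimethylsilyl)ethyl 2-[4-ethenyl-2-hydroxy-6-[(4-methoxybenzyl)oxy]-4-methyl-3-{3-[(tert-butyldimethylsilyl)oxy]prop-1-en-2-yl}cyclohexyl]acetate, configured as the target | C=C[C@]1(C)C[C@H](OCc2ccc(OC)cc2)[C@@H](CC(=O)OCC[Si](C)(C)C)[C@H](O)[C@@H]1C(=C)CO[Si](C)(C)C(C)(C)C
A2 | alternative 2 | 2-methylprop-2-enal (methacrolein) | CC(=C)C=O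
A3 | alternative 2 | (4S)-4-[(1E,3E)-4-[dimethyl(phenyl)silyl]buta-1,3-dien-1-yl]-2,2-dimethyl-1,3-dioxolane | C[Si](C)(c1ccccc1)/C=C/C=C/[C@H]1COC(C)(C)O1
A4 | alternative 2 | endo cyclohexene carbaldehyde: 2-[(4S)-2,2-dimethyl-1,3-dioxolan-4-yl]-5-[dimethyl(phenyl)silyl]-1-methylcyclohex-3-ene-1-carbaldehyde | O=C[C@]1(C)C[C@H]([Si](C)(C)c2ccccc2)C=C[C@@H]1[C@H]3COC(C)(C)O3
A5 | alternative 3 | cyclised hydroxy acrylate: 2-(trimethylsilyl)ethyl 2-[4-ethenyl-2-hydroxy-6-[(4-methoxybenzyl)oxy]-4-methyl-3-{3-[(tert-butyldimethylsilyl)oxy]prop-1-en-2-yl}cyclohexyl]prop-2-enoate, configured as the target | C=C[C@]1(C)C[C@H](OCc2ccc(OC)cc2)[C@@H](C(=C)C(=O)OCC[Si](C)(C)C)[C@H](O)[C@@H]1C(=C)CO[Si](C)(C)C(C)(C)C
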